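**Retrosynthetic overview**
1. Target 15 ⇒ C27 polyenynal 14 + ketone-stabilised ylide Ph3P=C(Me)COMe (Wittig, forms the enone C=C).
2. 14 ⇒ C25 aldehyde 12 + a masked C2 formyl ylide; 12 ⇒ C15 phosphonium salt 8 + C10 dialdehyde 9 (Wittig).
3. 8 ⇒ enol triflate 5 + (E)-enynol 6 (Sonogashira, ring–alkyne bond).
4. 5 ⇒ (S)-4-hydroxy enone 2 (conjugate reduction and enolate triflation); 2 ⇒ enone 1 by enantioselective allylic C–H hydroxylation, the C–O bond formation that sets the only stereocentre.
5. Rings: none is formed; the single carbocycle comes with 1.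

Assumption: 1, 6, 9 and the two phosphorus reagents of steps 7 and 8 are bought as catalogue chemicals; the target is the (R) alcohol (3R in carotenoid numbering) with all seven C=C bonds E, as the SMILES reads.

**Step 1**
Reactants: 1 2,6,6-trimethylcyclohex-2-en-1-one
Product: 2 (S)-4-hydroxy-2,6,6-trimethylcyclohex-2-en-1-one
Conditions: evolved P450-BM3 (CYP102A1) variant (cell-free extract), NADP+ (cat.), glucose dehydrogenase, D-glucose, O2 (air), KPi pH 7.5, 5% DMSO, 25 °C
Reagents that add atoms: dioxygen, O=O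
Why: Proposed new method: an engineered P450-BM3 monooxygenase, evolved by active-site saturation mutagenesis and screened for the (S)-alcohol, holds the small enone with C4 over the haem; compound I (Fe(IV)=O porphyrin radical cation) abstracts hydrogen from C4, the weakest C–H bond (secondary, allylic, radical delocalised over C4–C3–C2 into the carbonyl), and OH rebound at C4 on the face fixed by the pocket forms the C–O bond and sets the only stereocentre (rebound at the tertiary C2 is hindered and the electron-poor C=C resists epoxidation); the closest known reaction is the P450- and peroxygenase-catalysed enantioselective allylic C4 hydroxylation of the isomeric enone α-isophorone, not yet shown for this substrate.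

**Step 2**
Reactants: 2 (S)-4-hydroxy-2,6,6-trimethylcyclohex-2-en-1-one
Product: 3 (S)-2,6,6-trimethyl-4-(triethylsilyloxy)cyclohex-2-en-1-one
Conditions: TESCl, imidazole, CH2Cl2, 0 °C to rt
Reagents that add atoms: triethylsilyl chloride, CC[Si](Cl)(CC)CC
Why: Imidazole-assisted O-silylation masks the secondary allylic alcohol for the hydride and triflation chemistry; the base is far too weak to deprotonate C4, so the stereocentre is kept.

**Step 3**
Reactants: 3 (S)-2,6,6-trimethyl-4-(triethylsilyloxy)cyclohex-2-en-1-one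
Product: 5 (R)-2,6,6-trimethyl-4-(triethylsilyloxy)cyclohex-1-en-1-yl trifluoromethanesulfonate, via lithium enolate 4 (not isolated)
Conditions: L-Selectride, THF, −78 °C; then PhNTf2, −78 °C to rt
Reagents that add atoms: N-phenyl-bis(trifluoromethanesulfonimide), O=S(=O)(N(c1ccccc1)S(=O)(=O)C(F)(F)F)C(F)(F)F
Why: Conjugate hydride addition of the bulky borohydride to the β-unsubstituted enone (the carbonyl is shielded by the gem-dimethyl group) gives the tetrasubstituted enolate regiospecifically, and O-triflation traps it (reductive enol triflation); the carbinol centre is untouched and its label changes from S to R only because C3 becomes CH2.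

**Step 4**
Reactants: 5 (R)-2,6,6-trimethyl-4-(triethylsilyloxy)cyclohex-1-en-1-yl trifluoromethanesulfonate; 6 (E)-3-methylpent-2-en-4-yn-1-ol
Product: 7 (2E)-3-methyl-5-[(4R)-2,6,6-trimethyl-4-(triethylsilyloxy)cyclohex-1-en-1-yl]pent-2-en-4-yn-1-ol
Conditions: Pd(PPh3)4 (5 mol%), CuI (10 mol%), Et3N, DMF, degassed, rt to 40 °C
Reagents that add atoms: none
Why: Sonogashira coupling of the enol triflate with the terminal alkyne forms the ring–alkyne bond and carries the E geometry of the enynol through unchanged.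

**Step 5**
Reactants: 7 (2E)-3-methyl-5-[(4R)-2,6,6-trimethyl-4-(triethylsilyloxy)cyclohex-1-en-1-yl]pent-2-en-4-yn-1-ol
Product: 8 [(2E)-5-[(4R)-4-hydroxy-2,6,6-trimethylcyclohex-1-en-1-yl]-3-methylpent-2-en-4-yn-1-yl]triphenylphosphonium bromide
Conditions: PPh3·HBr, MeOH, 0 °C to rt, dark
Reagents that add atoms: triphenylphosphine hydrobromide, [Br-].c1ccc(cc1)[PH+](c1ccccc1)c1ccccc1
Why: Wittig salt formation from the primary allylic alcohol with Ph3P·HBr, while the acidic methanol removes the TES ether; the homoallylic secondary alcohol does not ionise, so the stereocentre is kept.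

**Step 6**
Reactants: 8 [(2E)-5-[(4R)-4-hydroxy-2,6,6-trimethylcyclohex-1-en-1-yl]-3-methylpent-2-en-4-yn-1-yl]triphenylphosphonium bromide; 9 (2E,4E,6E)-2,7-dimethylocta-2,4,6-trienedial
Product: 12 (2E,4E,6E,8E,10E)-13-[(4R)-4-hydroxy-2,6,6-trimethylcyclohex-1-en-1-yl]-2,7,11-trimethyltrideca-2,4,6,8,10-pentaen-12-ynal, via phosphorus ylide 10 (not isolated), via (8Z)-C25 aldehyde 11 (not isolated)
Conditions: 9 (3 equiv), NaOMe, CH2Cl2/MeOH, 0 °C to rt; then heptane/EtOAc, 80 °C
Reagents that add atoms: none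
Why: Wittig olefination of the semi-stabilised allylic ylide with one formyl group of the excess dialdehyde (the second is less electrophilic once the polyene has grown) gives the new CH=CH bond as an E/Z mixture, and the hindered Z isomer goes over to E on heating without iodine.

**Step 7**
Reactants: 12 (2E,4E,6E,8E,10E)-13-[(4R)-4-hydroxy-2,6,6-trimethylcyclohex-1-en-1-yl]-2,7,11-trimethyltrideca-2,4,6,8,10-pentaen-12-ynal
Product: 14 (2E,4E,6E,8E,10E,12E)-15-[(4R)-4-hydroxy-2,6,6-trimethylcyclohex-1-en-1-yl]-4,9,13-trimethylpentadeca-2,4,6,8,10,12-hexaen-14-ynal, via vinyl dioxolane 13 (not isolated)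
Conditions: (1,3-dioxolan-2-ylmethyl)triphenylphosphonium bromide, t-BuOK, THF, 0 °C to rt; then 1 M HCl (aq), THF, rt
Reagents that add atoms: (1,3-dioxolan-2-ylmethyl)triphenylphosphonium bromide, [Br-].C1COC(O1)C[P+](c1ccccc1)(c1ccccc1)c1ccccc1; water, O
Why: Wittig two-carbon homologation with a masked formylmethylene ylide cannot over-homologate because the product stays an acetal until the acid step, which hydrolyses the dioxolane and equilibrates the new enal bond to E.

**Step 8**
Reactants: 14 (2E,4E,6E,8E,10E,12E)-15-[(4R)-4-hydroxy-2,6,6-trimethylcyclohex-1-en-1-yl]-4,9,13-trimethylpentadeca-2,4,6,8,10,12-hexaen-14-ynal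
Product: 15 (3E,5E,7E,9E,11E,13E,15E)-18-[(4R)-4-hydroxy-2,6,6-trimethylcyclohex-1-en-1-yl]-3,7,12,16-tetramethyloctadeca-3,5,7,9,11,13,15-heptaen-17-yn-2-one
Conditions: 3-(triphenylphosphoranylidene)butan-2-one (2.5 equiv), toluene, 70 °C, Ar, dark
Reagents that add atoms: 3-(triphenylphosphoranylidene)butan-2-one, CC(=O)C(C)=P(c1ccccc1)(c1ccccc1)c1ccccc1
Why: Wittig olefination with the ketone-stabilised α-methyl ylide attacks only the unhindered aldehyde and gives the E-trisubstituted enone (acetyl trans to the chain), which completes the target.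

**Compound list**
1 | 2,6,6-trimethylcyclohex-2-en-1-one | CC1=CCCC(C)(C)C1=O | starting material
2 | (S)-4-hydroxy-2,6,6-trimethylcyclohex-2-en-1-one | O=C1C(C)=C[C@@H](O)CC1(C)C | intermediate
3 | (S)-2,6,6-trimethyl-4-(triethylsilyloxy)cyclohex-2-en-1-one | O=C1C(C)=C[C@@H](O[Si](CC)(CC)CC)CC1(C)C | intermediate
4 | lithium (R)-2,6,6-trimethyl-4-(triethylsilyloxy)cyclohex-1-en-1-olate | [Li+].[O-]C1=C(C)C[C@@H](O[Si](CC)(CC)CC)CC1(C)C | intermediate (not isolated)
5 | (R)-2,6,6-trimethyl-4-(triethylsilyloxy)cyclohex-1-en-1-yl trifluoromethanesulfonate | O=S(=O)(OC1=C(C)C[C@@H](O[Si](CC)(CC)CC)CC1(C)C)C(F)(F)F | intermediate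
6 | (E)-3-methylpent-2-en-4-yn-1-ol | C#C/C(C)=C/CO | starting material
7 | (2E)-3-methyl-5-[(4R)-2,6,6-trimethyl-4-(triethylsilyloxy)cyclohex-1-en-1-yl]pent-2-en-4-yn-1-ol | OC/C=C(\C)C#CC1=C(C)C[C@@H](O[Si](CC)(CC)CC)CC1(C)C | intermediate
8 | [(2E)-5-[(4R)-4-hydroxy-2,6,6-trimethylcyclohex-1-en-1-yl]-3-methylpent-2-en-4-yn-1-yl]triphenylphosphonium bromide | [Br-].c1ccccc1[P+](c1ccccc1)(c1ccccc1)C/C=C(\C)C#CC1=C(C)C[C@@H](O)CC1(C)C | intermediate
9 | (2E,4E,6E)-2,7-dimethylocta-2,4,6-trienedial | O=C/C(C)=C/C=C/C=C(C)/C=O | starting material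
10 | phosphorus ylide of 8, [(2E)-5-[(4R)-4-hydroxy-2,6,6-trimethylcyclohex-1-en-1-yl]-3-methylpent-2-en-4-yn-1-ylidene]triphenylphosphorane | c1ccccc1[P+](c1ccccc1)(c1ccccc1)[CH-]/C=C(\C)C#CC1=C(C)C[C@@H](O)CC1(C)C | intermediate (not isolated)
11 | (2E,4E,6E,8Z,10E)-13-[(4R)-4-hydroxy-2,6,6-trimethylcyclohex-1-en-1-yl]-2,7,11-trimethyltrideca-2,4,6,8,10-pentaen-12-ynal | O=C/C(C)=C/C=C/C=C(C)/C=C\C=C(/C)C#CC1=C(C)C[C@@H](O)CC1(C)C | intermediate (not isolated)
12 | (2E,4E,6E,8E,10E)-13-[(4R)-4-hydroxy-2,6,6-trimethylcyclohex-1-en-1-yl]-2,7,11-trimethyltrideca-2,4,6,8,10-pentaen-12-ynal | O=C/C(C)=C/C=C/C=C(C)/C=C/C=C(\C)C#CC1=C(C)C[C@@H](O)CC1(C)C | intermediate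
13 | 2-[(3E,5E,7E,9E,11E)-14-[(4R)-4-hydroxy-2,6,6-trimethylcyclohex-1-en-1-yl]-3,8,12-trimethyltetradeca-1,3,5,7,9,11-hexaen-13-yn-1-yl]-1,3-dioxolane, E/Z mixture at C1=C2 | C1COC(O1)C=C/C(C)=C/C=C/C=C(C)/C=C/C=C(\C)C#CC2=C(C)C[C@@H](O)CC2(C)C | intermediate (not isolated)
14 | (2E,4E,6E,8E,10E,12E)-15-[(4R)-4-hydroxy-2,6,6-trimethylcyclohex-1-en-1-yl]-4,9,13-trimethylpentadeca-2,4,6,8,10,12-hexaen-14-ynal | O=C/C=C/C(C)=C/C=C/C=C(C)/C=C/C=C(\C)C#CC1=C(C)C[C@@H](O)CC1(C)C | intermediate
15 | (3E,5E,7E,9E,11E,13E,15E)-18-[(4R)-4-hydroxy-2,6,6-trimethylcyclohex-1-en-1-yl]-3,7,12,16-tetramethyloctadeca-3,5,7,9,11,13,15-heptaen-17-yn-2-one | CC(=O)/C(C)=C/C=C/C(C)=C/C=C/C=C(C)/C=C/C=C(\C)C#CC1=C(C)C[C@@H](O)CC1(C)C | target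

**Count**
Total steps: 8. Longest linear sequence: 8 (1 → 2 → 3 → 5 → 7 → 8 → 12 → 14 → 15).

**Steps most likely to fail**

Step 1 (the proposed enzymatic hydroxylation): a variant with high (S) selectivity may not be found, or over-oxidation to the ene-dione may dominate. The fallback uses known chemistry, sets out from 1 and comes back at 2. Allylic oxidation of the γ-methylene of 1 (Pd(OH)2/C, t-BuOOH, K2CO3, CH2Cl2) gives 2,6,6-trimethylcyclohex-2-ene-1,4-dione F1, which is also the over-oxidation product of step 1 and a cheap catalogue chemical. Ruthenium-catalysed asymmetric transfer hydrogenation (RuCl(p-cymene)[TsDPEN], i-PrOH, with the catalyst enantiomer that gives the (S)-alcohol, expected to be (S,S) with the alkenyl arm in the place of the aryl group of the usual model) then reduces the unhindered C4 carbonyl to give 2. The stereocentre is then set by hydride delivery to C=O instead of by C–H hydroxylation.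

Step 5 (salt formation): the acidic conditions may ionise the enynyl allylic system and erode the E geometry next to the alkyne towards the less crowded Z form, or leave the TES ether partly in place. The fallback sets out from 7 and comes back at 8, and replaces the acid-mediated substitution by an SN2 sequence. Buffered fluoride (TBAF, AcOH, THF, 0 °C) gives (2E)-5-[(4R)-4-hydroxy-2,6,6-trimethylcyclohex-1-en-1-yl]-3-methylpent-2-en-4-yn-1-ol F2. Appel bromination of the primary allylic hydroxyl only (CBr4, PPh3, CH2Cl2, −30 °C) gives (1R)-4-[(3E)-5-bromo-3-methylpent-3-en-1-yn-1-yl]-3,5,5-trimethylcyclohex-3-en-1-ol F3. PPh3 in EtOAc at rt displaces the bromide to give 8.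

Step 7 (C2 homologation): the hot or strongly basic ylide step on a hydroxy polyenal and the acid hydrolysis may give low yield or geometric scrambling. The fallback sets out from 12 and comes back at 14. Horner–Wadsworth–Emmons reaction with diethyl cyanomethylphosphonate (NaH, THF, 0 °C) gives (2E,4E,6E,8E,10E,12E)-15-[(4R)-4-hydroxy-2,6,6-trimethylcyclohex-1-en-1-yl]-4,9,13-trimethylpentadeca-2,4,6,8,10,12-hexaen-14-ynenitrile F4, with a minor 2Z isomer that converges to E at the enal stage. DIBAL-H (3 equiv, CH2Cl2, −78 °C) followed by aqueous hydrolysis of the imine gives 14.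

**Further compounds**
F1 | step 1 | 2,6,6-trimethylcyclohex-2-ene-1,4-dione | CC1=CC(=O)CC(C)(C)C1=O
F2 | step 5 | (2E)-5-[(4R)-4-hydroxy-2,6,6-trimethylcyclohex-1-en-1-yl]-3-methylpent-2-en-4-yn-1-ol | OC/C=C(\C)C#CC1=C(C)C[C@@H](O)CC1(C)C
F3 | step 5 | (1R)-4-[(3E)-5-bromo-3-methylpent-3-en-1-yn-1-yl]-3,5,5-trimethylcyclohex-3-en-1-ol | BrC/C=C(\C)C#CC1=C(C)C[C@@H](O)CC1(C)C
F4 | step 7 | (2E,4E,6E,8E,10E,12E)-15-[(4R)-4-hydroxy-2,6,6-trimethylcyclohex-1-en-1-yl]-4,9,13-trimethylpentadeca-2,4,6,8,10,12-hexaen-14-ynenitrile | N#C/C=C/C(C)=C/C=C/C=C(C)/C=C/C=C(\C)C#CC1=C(C)C[C@@H](O)CC1(C)C
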